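I began with the easy step, the main step by itself: if X is lost with one constant k, the share of the charge left at time t is exp(−kt), and the size of the charge drops out.

| flask | X | G | time |
|---|---|---|---|
| midnight | 0.200 M | 0.0200 M |  |
| winter | 0.0800 M | 0.0200 M |  |
| spring | 0.200 M | 0.0600 M |  |
| dusk | 0.400 M | 0.0200 M |  |
| noon | 1.30 M | 0.0200 M | 5.9 h |

| run | time / h | [X] / M |
|---|---|---|
| midnight run | 0.98 | 0.1474 |
| midnight run | 2.0 | 0.1081 |
| midnight run | 3.0 | 0.0822 |
| midnight run | 3.9 | 0.0651 |
| midnight run | 4.9 | 0.0514 |
| midnight run | 5.9 | 0.0405 |
| winter run | 0.98 | 0.0599 |
| winter run | 2.0 | 0.0437 |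
| winter run | 3.0 | 0.0318 |
| winter run | 3.9 | 0.0268 |
| winter run | 4.9 | 0.0194 |
| winter run | 5.9 | 0.0148 |
| spring run | 0.98 | 0.1015 |
| spring run | 2.0 | 0.0519 |
| spring run | 3.0 | 0.0258 |
| spring run | 3.9 | 0.0146 |
| spring run | 4.9 | 0.0093 |
| spring run | 5.9 | 0.0044 |
| dusk run | 0.98 | 0.2951 |
| dusk run | 2.0 | 0.2200 |
| dusk run | 3.0 | 0.1664 |
| dusk run | 3.9 | 0.1319 |
| dusk run | 4.9 | 0.1002 |
| dusk run | 5.9 | 0.0786 |

(readings scatter by 0.001 M)

- the power of [G] that the first rate follows, about the charge of the midnight run; measure it at two percent of X made into J
- the power of [X] that the first rate follows, about the charge of the midnight run; measure it at two percent of X made into J (one fixed amount of J, the same in the runs compared)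
- X in the noon run at 5.9 h, as a share of the X charged
- which of these the readings show (the product kills the catalyst / the catalyst dies in pairs / nothing beyond the main steps / the catalyst dies by itself)



- Overall: X -> J, with G as catalyst.
- Constant volume, constant temperature.
- An order is taken over about fifteen percent of the charge, up and down.

 From the first reading, k came to 0.295 h⁻¹ in the winter run, 0.311 h⁻¹ in the midnight run and 0.310 h⁻¹ in the dusk run. I therefore took the power of [X] as 1, the pseudo-first-order case at fixed G. Carried to 5.9 h, this constant leaves 16.1 % of the noon charge.

The second process is a loss of G. Between the last two readings, k had sagged to 0.238 h⁻¹ in the midnight run and 0.243 h⁻¹ in the dusk run. The dusk run had made twice the J of the midnight run, yet it sagged no further, so I did not blame J. In the spring run, with 3.00 times the G, the mean constant up to 3.9 h stood at 0.970 of the first-reading constant, against 0.924 in the midnight run. Death in pairs was thus not seen, and I concluded that G dies by itself.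

The share left depends on the mean of the sagging curve, so I replaced the curve by that mean: the mean constant, the logarithm of charge over X left, divided by the time. Averaged over the midnight and dusk runs at 5.9 h, it is 0.273 h⁻¹, which leaves 19.9 %. Against the first-reading constant, the sag has raised my number by 3.9 percentage points.

The rest concerns G itself. The first-reading constant of 0.692 h⁻¹ in the spring run gives a mean power of 0.727 in [G] across the midnight and spring charges. This leaves my noon number unchanged, since the noon flask holds the G of the dusk run.

The forecast gave 0.77 and 1 for the powers of [G] and [X], 19.9 % left, and the catalyst dies by itself, reasoning that “Noon should match dusk and midnight”. Its power of [G] is a local value and differs from my mean across the two charges.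

The noon flask kept 19.8 % of its charge, more than the 18.2 % of the fit with the main steps and nothing more. The power of [G] came to 0.78 and that of [X] to 1.0, and the answer to what the readings show is that the catalyst dies by itself.

    2 G ⇌ G2, settled at all times (14.30 M⁻¹)
    G + X → J + G (22.07 M⁻¹ h⁻¹)
    G → Ky (0.08064 h⁻¹)

The noon mean constant was 0.274 h⁻¹. In the winter run, ln(2) over 0.273 h⁻¹ gives a half-time of 2.54 h, longer than the 2.33 h the run took.

Readings and results are calculated with constants of no real substance, noise included.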